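The cycloheptenone (ring B) is closed last, between a finished enol-ester cyclohexene (ring A) and a finished cyclopentene-fused γ-lactone (rings C and D). The feature exploited is the aldol unit formed by the ring-B ketone carbon, the adjacent B/C-fusion CH and the tertiary carbinol carbon C(OH)CH3 of ring C. Its C–C and C–O bonds lie cis on the lactone face. One intramolecular nitrile oxide–alkene cycloaddition forms both bonds, closes ring B and sets both stereocentres through a temporary isoxazoline, which is then cleaved reductively. The precursor is a nitromethyl-bearing ring A tied by an (E)-alkylidene carbon to the lactone, and its ring C still holds a trisubstituted alkene.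

Key step: step 13

Labels used below (target):
- Ring A = C-1 (CH bearing isopropenyl), C-2 (CH2), C-3 (C–OH), C-4 (C–CO2Me), C-5 and C-6 (A/B fusion CH; C-5 is next to the ketone).
- Ring B = C-5, C-7 (C=O), C-8, C-9, C-10 (=C), C-11 (=CH), C-6.
- Ring C = C-8, C-9, C-12 (CH–O), C-13 (CH2), C-14 (C(OH)CH3).
- Ring D = C-9, C-10, C-15 (lactone C=O), O, C-12.

Remark on the chemistry: β-keto esters are written as enols, as in the target, and centres that are lost again (C-4 in 5, C-10 in 18) are left undefined.

Step 1
Reactants: 1 cyclohex-2-en-1-one; 2 isopropenylboronic acid pinacol ester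
Product: 3 (S)-3-(prop-1-en-2-yl)cyclohexan-1-one
Conditions: [RhCl(C2H4)2]2 (1.5 mol %), (S)-BINAP (3.3 mol %), KOH (0.2 equiv), dioxane/H2O 10:1, 50 °C
Reagents that add atoms: none
Why: Rhodium-catalysed asymmetric 1,4-addition of an alkenylboron reagent (Hayashi–Miyaura reaction), in which the (S)-BINAP–rhodium alkenyl species should add to one enone face and so set C-1.

Step 2
Reactants: 3 (S)-3-(prop-1-en-2-yl)cyclohexan-1-one
Product: 4 methyl (4S)-2-hydroxy-4-(prop-1-en-2-yl)cyclohex-1-ene-1-carboxylate
Conditions: NaH (2.2 equiv), (MeO)2CO (5 equiv), THF, reflux; aq HCl work-up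
Reagents that add atoms: dimethyl carbonate COC(=O)OC
Why: Claisen-type C-acylation under equilibrating conditions should place the ester on the α-carbon remote from C-1, because only that β-keto ester gives an unstrained stabilised enolate, and the enol carries no new stereocentre.

Step 3
Reactants: 4 methyl (4S)-2-hydroxy-4-(prop-1-en-2-yl)cyclohex-1-ene-1-carboxylate
Product: 6 methyl (4S)-6-oxo-4-(prop-1-en-2-yl)cyclohex-1-ene-1-carboxylate, via α-selanyl keto ester 5 (not isolated)
Conditions: NaH, THF, 0 °C; PhSeCl, −78 °C; then 30% H2O2, CH2Cl2, 0 °C; used at once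
Reagents that add atoms: none
Why: Selenenylation of the sodium enolate outruns addition of PhSeCl to the isopropenyl group, and syn-elimination of the selenoxide can only take a C-5 hydrogen, which gives the C-4=C-5 enone ester (selenoxide elimination).

Step 4
Reactants: 6 methyl (4S)-6-oxo-4-(prop-1-en-2-yl)cyclohex-1-ene-1-carboxylate
Product: 8 methyl (3R,4R)-3-(dimethoxymethyl)-6-oxo-4-(prop-1-en-2-yl)cyclohex-1-ene-1-carboxylate, via TMS dienol ether 7 (not isolated)
Conditions: TMSOTf (1.5 equiv), Et3N (1.1 equiv), CH2Cl2, 0 °C; then HC(OMe)3 (3 equiv), −78 to −40 °C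
Reagents that add atoms: trimethyl orthoformate COC(OC)OC
Why: Soft enolisation removes the doubly vinylogous C-6 hydrogen to give the ester-conjugated linear dienol ether, which should attack the dimethoxycarbenium ion through its γ-terminus C-6 (vinylogous Mukaiyama reaction; the α-carbon C-4 is fully substituted) on the face anti to the neighbouring isopropenyl group, setting C-6 trans to C-1.

Step 5
Reactants: 8 methyl (3R,4R)-3-(dimethoxymethyl)-6-oxo-4-(prop-1-en-2-yl)cyclohex-1-ene-1-carboxylate
Product: 9 methyl (4R,5S,6S)-5-(dimethoxymethyl)-2-hydroxy-6-(nitromethyl)-4-(prop-1-en-2-yl)cyclohex-1-ene-1-carboxylate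
Conditions: MeNO2 (10 equiv), 1,1,3,3-tetramethylguanidine (10 mol %), THF, 0 °C to rt
Reagents that add atoms: nitromethane C[N+](=O)[O-]
Why: Michael addition of nitronate, in which axial (antiparallel) attack on the diequatorial half-chair, as in trans-fused octalones, puts CH2NO2 on C-5 trans to the isopropenyl group and cis to the C-6 substituent, and the reversible addition should converge on the same isomer because a pseudoaxial C-5 group avoids A(1,2) strain against the enol ester.

Step 6
Reactants: 9 methyl (4R,5S,6S)-5-(dimethoxymethyl)-2-hydroxy-6-(nitromethyl)-4-(prop-1-en-2-yl)cyclohex-1-ene-1-carboxylate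
Product: 10 methyl (4R,5S,6S)-5-formyl-2-hydroxy-6-(nitromethyl)-4-(prop-1-en-2-yl)cyclohex-1-ene-1-carboxylate
Conditions: 50% aq TFA, CHCl3, 0 °C
Reagents that add atoms: water O
Why: Acid-catalysed acetal hydrolysis frees the aldehyde while ester, enol and nitro group are inert, and C-6 keeps its equatorial, thermodynamically preferred configuration.

Step 7
Reactants: 11 (R)-4-(tert-butyldimethylsilyloxy)cyclopent-2-en-1-one
Product: 12 (1S,4R)-4-(tert-butyldimethylsilyloxy)-1-methylcyclopent-2-en-1-ol
Conditions: MeLi (1.2 equiv), Et2O, −78 °C; H2O quench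
Reagents that add atoms: methyllithium [Li]C
Why: 1,2-Addition of the hard organolithium to the enone carbonyl at low temperature should occur anti to the silyloxy group, so that the new tertiary hydroxyl on C-14 stands cis to the C-12 oxygen.

Step 8
Reactants: 12 (1S,4R)-4-(tert-butyldimethylsilyloxy)-1-methylcyclopent-2-en-1-ol
Product: 14 2-[(1S,5R)-5-(tert-butyldimethylsilyloxy)-3-methylcyclopent-2-en-1-yl]-N,N-dimethylacetamide, via ketene N,O-acetal 13 (not isolated)
Conditions: MeC(OMe)2NMe2 (5 equiv), toluene, 110 °C, MeOH distilled off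
Reagents that add atoms: N,N-dimethylacetamide dimethyl acetal CC(OC)(OC)N(C)C
Why: Eschenmoser–Claisen rearrangement, in which the ketene N,O-acetal formed on the tertiary hydroxyl undergoes a suprafacial [3,3] shift that carries the C-14–O configuration to the new C-9–C-10 bond, cis to the C-12 oxygen, and leaves the C-8=C-14 trisubstituted alkene.

Step 9
Reactants: 14 2-[(1S,5R)-5-(tert-butyldimethylsilyloxy)-3-methylcyclopent-2-en-1-yl]-N,N-dimethylacetamide
Product: 15 (3aS,6aR)-5-methyl-3,3a,6,6a-tetrahydro-2H-cyclopenta[b]furan-2-one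
Conditions: 1 M HCl, THF, 40 °C
Reagents that add atoms: none
Why: Acid removes the silyl ether and the freed cis γ-hydroxyl displaces protonated dimethylamine from the amide (lactonisation), which can only give the cis-fused bicycle and touches no stereocentre.

Step 10
Reactants: 15 (3aS,6aR)-5-methyl-3,3a,6,6a-tetrahydro-2H-cyclopenta[b]furan-2-one
Product: 17 (3R,3aS,6aR)-3-bromo-5-methyl-3,3a,6,6a-tetrahydro-2H-cyclopenta[b]furan-2-one, via silyl ketene acetal 16 (not isolated)
Conditions: LDA (1.1 equiv), THF, −78 °C; TMSCl (1.2 equiv); then NBS (1.05 equiv), −78 to 0 °C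
Reagents that add atoms: N-bromosuccinimide O=C1CCC(=O)N1Br
Why: The silyl ketene acetal is far more nucleophilic than the ring alkene and should take up bromine on the convex face (α-halogenation of an enol silane), at a centre that is lost again in the ylide.

Step 11
Reactants: 17 (3R,3aS,6aR)-3-bromo-5-methyl-3,3a,6,6a-tetrahydro-2H-cyclopenta[b]furan-2-one
Product: 19 (3aS,6aR)-5-methyl-3-(triphenyl-λ5-phosphanylidene)-3,3a,6,6a-tetrahydro-2H-cyclopenta[b]furan-2-one, via phosphonium bromide 18 (not isolated)
Conditions: PPh3 (1.2 equiv), Bu4NBr (10 mol %), MeCN, 80 °C; then 1 M NaOH, CH2Cl2, 0 °C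
Reagents that add atoms: triphenylphosphine c1ccc(cc1)P(c1ccccc1)c1ccccc1
Why: Quaternisation of PPh3 by the α-bromo lactone, helped by bromide-mediated epimerisation to the concave-face bromide that is open to convex-face attack, followed by deprotonation of the acidic salt, gives the ester-stabilised ylide (phosphonium ylide formation).

Step 12
Reactants: 10 methyl (4R,5S,6S)-5-formyl-2-hydroxy-6-(nitromethyl)-4-(prop-1-en-2-yl)cyclohex-1-ene-1-carboxylate; 19 lactone ylide
Product: 20 nitro (E)-alkylidene lactone (ring A of 10 joined through CH= to C-3 of lactone 15)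
Conditions: toluene, 70 °C, 19 (1.3 equiv)
Reagents that add atoms: none
Why: Wittig olefination by a stabilised ylide runs without added base, so the acidic nitromethyl and enol groups and the C-6 centre are left alone, and it should give the (E)-alkene in which C-6 is trans to the lactone carbonyl and therefore cis to C-9, as ring B requires.

Step 13
Reactants: 20 nitro (E)-alkylidene lactone
Product: 23 isoxazoline-bridged pentacycle (target skeleton in which C-7 is C=N and N is bonded to the oxygen on C-14), via O-Boc nitrile oxide 21 (not isolated), via O-Boc isoxazoline 22 (not isolated)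
Conditions: Boc2O (4 equiv), DMAP (0.3 equiv), toluene (2 mM), 20 added over 10 h, 50 °C; then K2CO3 (0.2 equiv), MeOH, 0 °C
Reagents that add atoms: none
Why: Boc2O/DMAP caps the enol as its tert-butyl carbonate (blocking enolate chemistry and retro-Michael loss of nitromethane) and dehydrates the primary nitro group to nitrile oxide 21, whose carbon C-7 and oxygen add in one concerted, suprafacial [3+2] step across the C-8=C-14 alkene, after which brief methanolysis frees the enol. The closest known reaction type is the intramolecular nitrile oxide–alkene cycloaddition used to build six- and seven-membered carbocycles as masked aldols. Ring B closes in the fused mode by C-7–C-8 bond formation (seven-membered, dipole carbon to the proximal alkene carbon), and the temporary isoxazoline closes by O–C-14 bond formation at the distal, more substituted carbon, which is also the electronically preferred regiochemistry. C-8 and C-14 are both set by the tether, because the rigid (E)-alkylidene carbon C-11 is anchored on ring D and lets the dipole reach only the concave, lactone-side face of ring C, placing C-7 and the oxygen cis to C-10 and the methyl group on the convex face. Chemoselectivity is needed against the isopropenyl group, the conjugated alkenes and dimerisation: the axial dipole is 1,3-trans to the equatorial isopropenyl group and cannot span to it, the C-10=C-11 and C-3=C-4 bonds are too close to be reached, and slow addition at high dilution should hold back furoxan formation.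

Step 14
Reactants: 23 isoxazoline-bridged pentacycle
Product: 25 target CNP0268969.1, via β-hydroxy imine 24 (not isolated)
Conditions: Mo(CO)6 (1.2 equiv), MeCN/H2O 10:1, 80 °C
Reagents that add atoms: water O
Why: Zerovalent molybdenum cleaves the N–O bond and the β-hydroxy imine hydrolyses in the wet medium (reductive isoxazoline opening), which unveils the C-7 ketone and the C-14 hydroxyl without touching the alkenes or any stereocentre.

Compound list
1 | cyclohex-2-en-1-one | O=C1C=CCCC1 | starting material
2 | isopropenylboronic acid pinacol ester | C=C(C)B1OC(C)(C)C(C)(C)O1 | starting material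
3 | (S)-3-(prop-1-en-2-yl)cyclohexan-1-one | C=C(C)[C@@H]1CC(=O)CCC1 | intermediate
4 | methyl (4S)-2-hydroxy-4-(prop-1-en-2-yl)cyclohex-1-ene-1-carboxylate (enol of the β-keto ester) | C=C(C)[C@@H]1CC(O)=C(C(=O)OC)CC1 | intermediate
5 | methyl (4S)-2-oxo-1-(phenylselanyl)-4-(prop-1-en-2-yl)cyclohexane-1-carboxylate, C1 epimers (not isolated) | C=C(C)[C@@H]1CC(=O)C(C(=O)OC)([Se]c2ccccc2)CC1 | intermediate
6 | methyl (4S)-6-oxo-4-(prop-1-en-2-yl)cyclohex-1-ene-1-carboxylate | C=C(C)[C@@H]1CC(=O)C(C(=O)OC)=CC1 | intermediate
7 | methyl (4R)-4-(prop-1-en-2-yl)-2-(trimethylsilyloxy)cyclohexa-1,5-diene-1-carboxylate (not isolated) | C=C(C)[C@@H]1CC(O[Si](C)(C)C)=C(C(=O)OC)C=C1 | intermediate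
8 | methyl (3R,4R)-3-(dimethoxymethyl)-6-oxo-4-(prop-1-en-2-yl)cyclohex-1-ene-1-carboxylate (substituents trans) | C=C(C)[C@@H]1CC(=O)C(C(=O)OC)=C[C@H]1C(OC)OC | intermediate
9 | methyl (4R,5S,6S)-5-(dimethoxymethyl)-2-hydroxy-6-(nitromethyl)-4-(prop-1-en-2-yl)cyclohex-1-ene-1-carboxylate (6-CH2NO2 cis to the 5-substituent, 5-substituent trans to isopropenyl) | C=C(C)[C@@H]1CC(O)=C(C(=O)OC)[C@@H](C[N+](=O)[O-])[C@H]1C(OC)OC | intermediate
10 | methyl (4R,5S,6S)-5-formyl-2-hydroxy-6-(nitromethyl)-4-(prop-1-en-2-yl)cyclohex-1-ene-1-carboxylate | C=C(C)[C@@H]1CC(O)=C(C(=O)OC)[C@@H](C[N+](=O)[O-])[C@H]1C=O | intermediate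
11 | (R)-4-(tert-butyldimethylsilyloxy)cyclopent-2-en-1-one | CC(C)(C)[Si](C)(C)O[C@H]1C=CC(=O)C1 | starting material
12 | (1S,4R)-4-(tert-butyldimethylsilyloxy)-1-methylcyclopent-2-en-1-ol (OH cis to OTBS) | CC(C)(C)[Si](C)(C)O[C@H]1C=C[C@@](C)(O)C1 | intermediate
13 | 1-(dimethylamino)vinyl ether of 12 (ketene N,O-acetal, not isolated) | CC(C)(C)[Si](C)(C)O[C@H]1C=C[C@@](C)(OC(=C)N(C)C)C1 | intermediate
14 | 2-[(1S,5R)-5-(tert-butyldimethylsilyloxy)-3-methylcyclopent-2-en-1-yl]-N,N-dimethylacetamide (cis) | CN(C)C(=O)C[C@H]1C=C(C)C[C@H]1O[Si](C)(C)C(C)(C)C | intermediate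
15 | (3aS,6aR)-5-methyl-3,3a,6,6a-tetrahydro-2H-cyclopenta[b]furan-2-one (cis-fused) | O=C1C[C@H]2C=C(C)C[C@H]2O1 | intermediate
16 | trimethylsilyl ketene acetal of 15 (not isolated) | C[Si](C)(C)OC1=C[C@H]2C=C(C)C[C@H]2O1 | intermediate
17 | (3R,3aS,6aR)-3-bromo-5-methyl-3,3a,6,6a-tetrahydro-2H-cyclopenta[b]furan-2-one (Br on the convex face) | O=C1[C@H](Br)[C@H]2C=C(C)C[C@H]2O1 | intermediate
18 | (5-methyl-2-oxo-3,3a,6,6a-tetrahydro-2H-cyclopenta[b]furan-3-yl)triphenylphosphonium bromide, C3 undefined (not isolated) | O=C1C([P+](c3ccccc3)(c3ccccc3)c3ccccc3)[C@H]2C=C(C)C[C@H]2O1.[Br-] | intermediate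
19 | (3aS,6aR)-5-methyl-3-(triphenyl-λ5-phosphanylidene)-3,3a,6,6a-tetrahydro-2H-cyclopenta[b]furan-2-one | O=C1C(=P(c3ccccc3)(c3ccccc3)c3ccccc3)[C@H]2C=C(C)C[C@H]2O1 | intermediate
20 | nitro (E)-alkylidene lactone: ring A of 10 joined through CH= to C-3 of lactone 15, ring-A carbon trans to the lactone C=O | C=C(C)[C@@H]1CC(O)=C(C(=O)OC)[C@@H](C[N+](=O)[O-])[C@H]1/C=C2/C(=O)O[C@@H]3CC(C)=C[C@H]23 | intermediate
21 | nitrile oxide of 20 as enol tert-butyl carbonate (not isolated) | C=C(C)[C@@H]1CC(OC(=O)OC(C)(C)C)=C(C(=O)OC)[C@@H](C#[N+][O-])[C@H]1/C=C2/C(=O)O[C@@H]3CC(C)=C[C@H]23 | intermediate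
22 | isoxazoline-bridged pentacycle as enol tert-butyl carbonate (not isolated) | C=C(C)[C@@H]1CC(OC(=O)OC(C)(C)C)=C(C(=O)OC)[C@H]2C(=N5)[C@@H]3[C@@H]4C(=C[C@H]21)C(=O)O[C@@H]4C[C@]3(C)O5 | intermediate
23 | isoxazoline-bridged pentacycle (C-7=N–O–C-14; all four ring-B hydrogens on one face) | C=C(C)[C@@H]1CC(O)=C(C(=O)OC)[C@H]2C(=N5)[C@@H]3[C@@H]4C(=C[C@H]21)C(=O)O[C@@H]4C[C@]3(C)O5 | intermediate
24 | β-hydroxy imine (C-7=NH, C-14–OH; not isolated) | C=C(C)[C@@H]1CC(O)=C(C(=O)OC)[C@H]2C(=N)[C@@H]3[C@@H]4C(=C[C@H]21)C(=O)O[C@@H]4C[C@]3(C)O | intermediate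
25 | CNP0268969.1 | C=C(C)[C@@H]1CC(O)=C(C(=O)OC)[C@H]2C(=O)[C@@H]3[C@@H]4C(=C[C@H]21)C(=O)O[C@@H]4C[C@]3(C)O | target

Total steps: 14. Longest linear sequence: 9 (steps 1–6 and 12–14).

Steps most likely to fail

Step 4. Three processes could spoil it:
- Silylation may go to the cross-conjugated α′ side.
- The carbenium ion may then be taken up at that α′ position.
- The γ-acetal may lose methanol to a dienyl enol ether under the Lewis acid.

The fallback reverses the order in which the two neighbouring ring-A substituents enter. It sets out from boronate 2 and comes back at 8.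
- Commercial 4-oxocyclohexane-1-carbaldehyde is acetalised selectively at the aldehyde (HC(OMe)3, catalytic acid) to 4-(dimethoxymethyl)cyclohexan-1-one F1.
- Enantioselective deprotonation with a lithium bis(1-phenylethyl)amide (enantiomer chosen for the sense needed) and TMSCl as internal quench gives (R)-4-(dimethoxymethyl)-1-(trimethylsilyloxy)cyclohex-1-ene F2.
- Saegusa oxidation with Pd(OAc)2 gives (R)-4-(dimethoxymethyl)cyclohex-2-en-1-one F3.
- Addition of 2 under the catalyst of step 1 should occur anti to the acetal, with substrate and catalyst matched. It gives trans-4-(dimethoxymethyl)-3-(prop-1-en-2-yl)cyclohexan-1-one F4.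
- NaH/(MeO)2CO gives the β-keto ester methyl 5-(dimethoxymethyl)-2-hydroxy-4-(prop-1-en-2-yl)cyclohex-1-ene-1-carboxylate F5.
- Selenenylation gives the α-phenylselanyl keto ester F6, and H2O2 delivers 8.

Step 13. Dimerisation of the nitrile oxide to a furoxan may outrun the slow seven-ring closure. The fallback changes the dipole to a silyl nitronate, which cannot dimerise. It sets out from 20 and comes back at 23.
- TMSCl/Et3N in toluene silylates both the enol and the nitro group to the bis-silylated silyl nitronate F10.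
- On warming, F10 should undergo the intramolecular silyl nitronate–alkene cycloaddition on the same concave face to the N-(trimethylsilyloxy)isoxazolidine F11.
- Dilute acid then eliminates silanol across C-7–N and cleaves the silyl enol ether to give 23.

Step 11. Three processes could spoil it:
- Backside attack of PPh3 on the convex-face bromide is shielded by ring C.
- Dehydrobromination to the butenolide may take over.
- Halophilic debromination may take over.

The fallback builds the lactone ring around a preformed ylide. It sets out from 12 and comes back at 19, so it also bypasses steps 8–10.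
- Alcohol 12 is deprotonated (n-BuLi) and acylated with methyl chloroformate to the tertiary allylic methyl carbonate F7.
- Buffered desilylation (TBAF/AcOH) gives the hydroxy carbonate F8.
- Addition of the hydroxyl to (triphenylphosphoranylidene)ketene (THF, 60 °C) gives the acyclic ester ylide F9.
- Catalytic Pd(PPh3)4 then effects a Tsuji–Trost closure. Zerovalent palladium ionises the carbonate anti, and the ylide carbon attacks C-9 anti to the metal (net retention, cis-fused lactone).
- The methoxide released deprotonates the phosphonium ion to give 19.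

Further compounds
F1 | step 4 | 4-(dimethoxymethyl)cyclohexan-1-one | O=C1CCC(C(OC)OC)CC1
F2 | step 4 | (R)-4-(dimethoxymethyl)-1-(trimethylsilyloxy)cyclohex-1-ene | C[Si](C)(C)OC1=CC[C@H](C(OC)OC)CC1
F3 | step 4 | (R)-4-(dimethoxymethyl)cyclohex-2-en-1-one | O=C1C=C[C@H](C(OC)OC)CC1
F4 | step 4 | trans-4-(dimethoxymethyl)-3-(prop-1-en-2-yl)cyclohexan-1-one | C=C(C)[C@@H]1CC(=O)CC[C@H]1C(OC)OC
F5 | step 4 | methyl 5-(dimethoxymethyl)-2-hydroxy-4-(prop-1-en-2-yl)cyclohex-1-ene-1-carboxylate (trans) | C=C(C)[C@@H]1CC(O)=C(C(=O)OC)C[C@H]1C(OC)OC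
F6 | step 4 | α-phenylselanyl keto ester of F5 (C1 epimers) | C=C(C)[C@@H]1CC(=O)C(C(=O)OC)([Se]c2ccccc2)C[C@H]1C(OC)OC
F7 | step 11 | methyl carbonate of 12 | CC(C)(C)[Si](C)(C)O[C@H]1C=C[C@@](C)(OC(=O)OC)C1
F8 | step 11 | (1S,4R)-4-hydroxy-1-methylcyclopent-2-en-1-yl methyl carbonate | O[C@H]1C=C[C@@](C)(OC(=O)OC)C1
F9 | step 11 | (triphenylphosphoranylidene)acetate ester of F8 | O=C(C=P(c1ccccc1)(c1ccccc1)c1ccccc1)O[C@H]1C=C[C@@](C)(OC(=O)OC)C1
F10 | step 13 | bis-silylated silyl nitronate of 20 | C=C(C)[C@@H]1CC(O[Si](C)(C)C)=C(C(=O)OC)[C@@H](C=[N+]([O-])O[Si](C)(C)C)[C@H]1/C=C2/C(=O)O[C@@H]3CC(C)=C[C@H]23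
F11 | step 13 | N-(trimethylsilyloxy)isoxazolidine pentacycle (C-7 undefined) | C=C(C)[C@@H]1CC(O[Si](C)(C)C)=C(C(=O)OC)[C@H]2C(N5O[Si](C)(C)C)[C@@H]3[C@@H]4C(=C[C@H]21)C(=O)O[C@@H]4C[C@]3(C)O5
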